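**Retrosynthetic overview**

1. Ring letters: A azepanone, B cyclohexene, C pyrrolidine, D seven-membered carbocycle, E fulvene five-ring, F dihydropyran. The enol acetate is made last from ring E ketone 31. Ring A is opened at its Mannich retron N–CH2–CH(CH3)–C=O (formaldehyde).
2. Enabling feature: in the keto tautomer of the acetoxyfulvene, ring F is a cyclic vinylogous ester of the ring E carbonyl. The ring F CH2 bound to ring E sits on the α-carbon of that ketone, so it is a β-acceptor carbon once drawn as an exocyclic methylene. The O-bound sp2 carbon shared by rings D and F is the δ-carbon of the dienone O=C–C=C–C=C that runs through ring E. The CH2–O unit between these two acceptor carbons is methanol, clipped in by its C–H and O–H bonds (key step), with a sulfonyl leaving group on the δ-carbon.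
3. Ring B: the tertiary carbinol is the aldol retron of a 1,2-diketone on ring E and a methyl ketone. The methyl ketone is masked, together with the amine, as an exocyclic enecarbamate on ring C.
4. Rings D and E: one allenic Pauson–Khand reaction of a sulfonylallene–ynedione. The sulfonyl group builds the allene, steers the seven-ring cyclocarbonylation and leaves in the key step.
5. Stereochemistry: one centre comes from a catalytic nitro-Michael addition and the quaternary carbon from anti alkylation. The carbinolamine, carbinol and C-methyl carbons follow from ring constraints and equilibration. Order of ring formation: C, then D and E together, B, F, A.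

Key step: step 15

Assumption: the C-methyl carbon next to the ring A ketone is epimerisable and the configuration drawn is taken to be the more stable one; compounds 23 to 29 are drawn as closed N-Boc carbinolamines, which may be in ring–chain equilibrium with the keto carbamates.

**Step 1**
Reactants: 1 tert-butyldimethyl(prop-2-yn-1-yloxy)silane; 2 oxetane
Product: 3 6-[(tert-butyldimethylsilyl)oxy]hex-4-yn-1-ol
Conditions: nBuLi, THF, −78 °C; then 2, BF3·OEt2, −78 °C; aqueous work-up
Reagents that add atoms: none
Why: Lewis-acid-assisted SN2 opening of oxetane by a lithium acetylide is a standard three-carbon homologation and forms no stereocentre.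

**Step 2**
Reactants: 3 6-[(tert-butyldimethylsilyl)oxy]hex-4-yn-1-ol
Product: 4 6-[(tert-butyldimethylsilyl)oxy]hex-4-ynal
Conditions: TEMPO (10 mol%), PhI(OAc)2, CH2Cl2, rt
Reagents that add atoms: none
Why: The oxoammonium-catalysed oxidation stops at the aldehyde, tolerates the alkyne and the silyl ether, and involves no stereocentre.

**Step 3**
Reactants: 4 6-[(tert-butyldimethylsilyl)oxy]hex-4-ynal
Product: 6 (E)-nitroalkene, via nitroaldol 5 (not isolated)
Conditions: MeNO2 (5 equiv), piperidine (10 mol%), 4 Å molecular sieves, toluene, reflux
Reagents that add atoms: nitromethane C[N+](=O)[O-]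
Why: Henry addition and amine-catalysed dehydration over molecular sieves in one flask should give the conjugated nitroalkene, the E isomer being the thermodynamic product at reflux, and no stereocentre persists.

**Step 4**
Reactants: 6 (E)-nitroalkene; 7 methyl acetoacetate
Product: 8 (S)-γ-nitro β-keto ester (epimers at the acidic carbon)
Conditions: NiBr2[(S,S)-N,N'-dibenzylcyclohexane-1,2-diamine]2 (2 mol%), toluene, rt
Reagents that add atoms: none
Why: In this catalytic enantioselective Michael addition of a 1,3-dicarbonyl compound to a nitroalkene the chiral divalent nickel enolate attacks one face of 6 and sets the only stereocentre made by catalysis (the diamine enantiomer is the one that gives the S configuration, the antipodal complex being equally available should the sense of induction prove opposite), while the acidic carbon between the carbonyl groups stays a mixture that is levelled in step 5.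

**Step 5**
Reactants: 8 (S)-γ-nitro β-keto ester
Product: 10 cyclic enamino ester, via amino keto ester 9 (not isolated)
Conditions: Zn, AcOH, EtOH, 0 °C to rt
Reagents that add atoms: none
Why: Zinc in acetic acid reduces the aliphatic nitro group to the amine without touching the alkyne or the silyl ether, and the amine condenses at once with the ketone (imine–enamine condensation, five-membered ring C) to the conjugated enamino ester, so that the epimeric carbon becomes planar and the catalytic stereocentre is untouched.

**Step 6**
Reactants: 10 cyclic enamino ester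
Product: 11 quaternary imine ester (C-methyl trans to the side chain)
Conditions: LiN(SiMe3)2, THF, −78 °C; MeI, −78 to 0 °C
Reagents that add atoms: iodomethane CI
Why: Alkylation of the lithium aza-enolate of the vinylogous carbamate takes place at carbon (metalloenamine alkylation), and iodomethane approaches the flat five-membered ring anti to the neighbouring side chain, which sets the quaternary stereocentre by substrate control.

**Step 7**
Reactants: 11 quaternary imine ester
Product: 12 exocyclic enecarbamate ester
Conditions: Boc2O, DMAP (10 mol%), MeCN, 40 °C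
Reagents that add atoms: di-tert-butyl dicarbonate CC(C)(C)OC(=O)OC(=O)OC(C)(C)C
Why: N-Acylation of the ketimine is followed by loss of a proton from the 2-methyl group, the only enolisable position because the other α-carbon is quaternary, and gives the exocyclic enecarbamate that masks amine and methyl ketone in one group without touching a stereocentre.

**Step 8**
Reactants: 12 exocyclic enecarbamate ester
Product: 14 terminal alkyne, via aldehyde 13 (not isolated)
Conditions: iBu2AlH (1.1 equiv), CH2Cl2, −78 °C; MeOH; then K2CO3, dimethyl (1-diazo-2-oxopropyl)phosphonate, 0 °C to rt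
Reagents that add atoms: dimethyl (1-diazo-2-oxopropyl)phosphonate CC(=O)C(=[N+]=[N-])P(=O)(OC)OC
Why: Partial reduction of the hindered methyl ester stops at the aluminium hemiacetal at low temperature, and the aldehyde set free by methanol is homologated in the same flask by the Ohira–Bestmann variant of the Seyferth–Gilbert reaction, the quaternary α-carbon excluding epimerisation.

**Step 9**
Reactants: 14 terminal alkyne
Product: 15 propargylic alcohol
Conditions: nBu4NF, THF, 0 °C
Reagents that add atoms: none
Why: Fluoride-induced desilylation is orthogonal to the carbamate, the enecarbamate and both alkynes and touches no stereocentre.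

**Step 10**
Reactants: 15 propargylic alcohol; 16 N,N'-dimethoxy-N,N'-dimethyloxamide
Product: 19 alkynyl 1,2-diketone, via magnesium hemiaminal 17 (not isolated), via dimagnesium salt 18 (not isolated)
Conditions: 16, EtMgBr (1.0 equiv), THF, −78 to −20 °C; separately 15, EtMgBr (2.1 equiv), THF, 40 °C; combine, 0 °C to rt; aqueous work-up
Reagents that add atoms: ethylmagnesium bromide CC[Mg]Br
Why: In this double Weinreb ketone synthesis on the oxalic diamide each organomagnesium adds once to one amide carbonyl and both chelated tetrahedral intermediates persist until work-up, so that the unsymmetrical alkynyl 1,2-diketone is released only on quenching, the side-chain alkoxide staying inert and no stereocentre being touched.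

**Step 11**
Reactants: 19 alkynyl 1,2-diketone
Product: 21 sulfonylallene ynedione, via propargyl sulfinate 20 (not isolated)
Conditions: PhS(O)Cl, Et3N, CH2Cl2, −78 to 0 °C; then AgSbF6 (5 mol%), CH2Cl2, rt
Reagents that add atoms: benzenesulfinyl chloride O=S(Cl)c1ccccc1
Why: O-Sulfinylation of the primary propargylic alcohol and silver-catalysed [2,3]-sigmatropic rearrangement of the propargyl sulfinate deliver the 1-sulfonylallene directly at the sulfone level, without an oxidant that would attack the enecarbamate, and no stereocentre is formed.

**Step 12**
Reactants: 21 sulfonylallene ynedione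
Product: 22 tricyclic dienone (rings C D E)
Conditions: [RhCl(CO)2]2 (5 mol%), CO (1 atm), toluene, 90 °C
Reagents that add atoms: carbon monoxide [C-]#[O+]
Why: In the allenic Pauson–Khand reaction monovalent rhodium couples the alkyne with the terminal C=C of the 1-sulfonylallene and inserts CO, the reaction type known to turn four-atom-tethered sulfonylallenynes into bicyclo[5.3.0]deca-1,7-dien-9-ones, here helped by the quaternary carbon in the tether, and rings D and E arise without a new stereocentre.

**Step 13**
Reactants: 22 tricyclic dienone
Product: 23 tetracyclic N-Boc carbinolamine (rings B C D E)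
Conditions: Sc(OTf)3 (10 mol%), MeCN/H2O 20:1, 0 °C to rt
Reagents that add atoms: water O
Why: Lewis-acid-promoted addition of the enecarbamate carbon to the chelated, ring-E-bound carbonyl of the 1,2-diketone (aza-ene or Mukaiyama-type aldol addition, possible only now that the linear alkyne has become a cis alkene) closes six-membered ring B, water traps the N-acyliminium ion on the face of the angular methyl group because only a cis B/C fusion is within reach, and the reversibly formed carbinol carbon is drawn as the epimer with propionyl cis to nitrogen, the one that step 16 selects.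

**Step 14**
Reactants: 23 tetracyclic N-Boc carbinolamine
Product: 26 exocyclic methylene ketone, via Mannich base 24 (not isolated), via methiodide 25 (not isolated)
Conditions: Me2N=CH2+ I− (1.1 equiv), iPr2NEt, CH2Cl2, 0 °C; then MeI, rt; then aq NaHCO3; used without storage
Reagents that add atoms: N,N-dimethylmethyleneiminium iodide C[N+](C)=C.[I-]
Why: The ring E methylene flanked by the ketone and the vinyl sulfone is by far the most acidic position, so that aminomethylation with the preformed iminium salt (Mannich reaction), quaternisation and E1cB loss of trimethylamine should give the α-methylene ketone without touching the ethyl ketone or any stereocentre.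

**Step 15**
Reactants: 26 exocyclic methylene ketone; 27 methanol
Product: 29 pentacyclic vinylogous ester (rings B to F), via hydroxyethyl ketone 28 (not isolated)
Conditions: (nBu4N)4[W10O32] (2 mol%), MeOH/MeCN 1:1 (0.02 M), 390 nm LED, N2, 20 °C; then Et3N (3 equiv), same flask, rt
Reagents that add atoms: none
Why: Proposed new method: excited decatungstate abstracts a hydrogen atom from methanol, the nucleophilic hydroxymethyl radical adds to the CH2 terminus of the exocyclic enone of 26 (new C–C bond), the delocalised radical takes hydrogen back from the reduced tungstate to give γ-hydroxy ketone 28, and after addition of Et3N the hydroxyl oxygen adds to the sulfonyl-bearing carbon at the δ-end of the ring E dienone and benzenesulfinate leaves (new C–O bond), so that methanol is clipped through its C–H and its O–H bond across the two acceptor carbons of one carbonyl group. The closest known reaction types are the photocatalytic hydrogen-atom-transfer Giese addition of alcohols to acrylates that ends in lactonisation and the addition–elimination of alkoxides on β-sulfonyl enones; their union on a 5-methylidene-4-(sulfonylalkylidene)cyclopent-2-enone is new. Ring F closes by a 6-endo-trig addition–elimination, while the five-membered lactol that the same hydroxyl group can form at the ring E ketone is reversible and drains into the vinylogous ester. The only new stereocentre, the ring E carbon that carries the new chain, is not controlled and becomes planar in step 17. The step needs hydrogen abstraction from methanol and not from the substrate, which the large excess of methanol and the electron-poor carbamate nitrogen secure, and radical attack at one alkene only, which is secured because the other two C=C bonds of the chromophore are tetrasubstituted and the 1,2-diketone and the enecarbamate were already used up in step 13.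

**Step 16**
Reactants: 29 pentacyclic vinylogous ester
Product: 31 hexacyclic ketone (keto tautomer of the deacetyl target), via cyclic imine 30 (not isolated)
Conditions: CF3CO2H/CH2Cl2 1:4, 0 °C, evaporate; NaOAc/AcOH buffer (pH 5), MeCN/H2O, rt; then 37% aq CH2O (1.2 equiv), 40 °C
Reagents that add atoms: formaldehyde C=O; water O
Why: Loss of the Boc group frees the carbinolamine and its cyclic imine 30, whose nitrogen takes up formaldehyde to an N-methylene iminium ion that is attacked by the enol of the ethyl ketone (intramolecular Mannich reaction, seven-membered ring A), water returns to the imine carbon on the only face that keeps rings B and C cis-fused, and since the Mannich, aldol and carbinolamine bonds are all reversible in the buffer the carbinol carbon (only the epimer with the acyl chain cis to nitrogen can be bridged) and the C-methyl carbon (by enolisation) settle under thermodynamic control.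

**Step 17**
Reactants: 31 hexacyclic ketone
Product: 32 target CNP0309418.1
Conditions: Ac2O (1.2 equiv), Et3N, CH2Cl2, 0 °C
Reagents that add atoms: acetic anhydride CC(=O)OC(C)=O
Why: The ring E C–H between the ketone and the vinylogous ester is by far the most acidic site because its loss gives a cyclopentadienide-like oxidofulvene, and O-acylation of this anion (enol ester formation) should give the acetoxyfulvene while the two hindered tertiary hydroxyl groups stay free in the absence of an acyl-transfer catalyst, the uncontrolled ring E carbon becoming planar and no other stereocentre being touched.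

**Compound list**

1 | tert-butyldimethyl(prop-2-yn-1-yloxy)silane | C#CCO[Si](C)(C)C(C)(C)C | starting material
2 | oxetane | C1COC1 | starting material
3 | 6-[(tert-butyldimethylsilyl)oxy]hex-4-yn-1-ol | OCCCC#CCO[Si](C)(C)C(C)(C)C | intermediate
4 | 6-[(tert-butyldimethylsilyl)oxy]hex-4-ynal | O=CCCC#CCO[Si](C)(C)C(C)(C)C | intermediate
5 | 7-[(tert-butyldimethylsilyl)oxy]-1-nitrohept-5-yn-2-ol (racemic nitroaldol) | [O-][N+](=O)CC(O)CCC#CCO[Si](C)(C)C(C)(C)C | intermediate
6 | (E)-tert-butyldimethyl[(7-nitrohept-6-en-2-yn-1-yl)oxy]silane | [O-][N+](=O)/C=C/CCC#CCO[Si](C)(C)C(C)(C)C | intermediate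
7 | methyl acetoacetate | CC(=O)CC(=O)OC | starting material
8 | methyl (3S)-2-acetyl-8-[(tert-butyldimethylsilyl)oxy]-3-(nitromethyl)oct-6-ynoate (epimers at C2) | [O-][N+](=O)C[C@@H](CCC#CCO[Si](C)(C)C(C)(C)C)C(C(C)=O)C(=O)OC | intermediate
9 | methyl (3S)-2-acetyl-3-(aminomethyl)-8-[(tert-butyldimethylsilyl)oxy]oct-6-ynoate | NC[C@@H](CCC#CCO[Si](C)(C)C(C)(C)C)C(C(C)=O)C(=O)OC | intermediate
10 | methyl (4S)-4-{5-[(tert-butyldimethylsilyl)oxy]pent-3-yn-1-yl}-2-methyl-4,5-dihydro-1H-pyrrole-3-carboxylate | CC1=C(C(=O)OC)[C@H](CCC#CCO[Si](C)(C)C(C)(C)C)CN1 | intermediate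
11 | methyl (3S,4R)-3-{5-[(tert-butyldimethylsilyl)oxy]pent-3-yn-1-yl}-4,5-dimethyl-3,4-dihydro-2H-pyrrole-4-carboxylate (C-methyl trans to the side chain) | CC1=NC[C@@H](CCC#CCO[Si](C)(C)C(C)(C)C)[C@@]1(C)C(=O)OC | intermediate
12 | 1-tert-butyl 3-methyl (3R,4S)-4-{5-[(tert-butyldimethylsilyl)oxy]pent-3-yn-1-yl}-3-methyl-2-methylidenepyrrolidine-1,3-dicarboxylate | C=C1N(C(=O)OC(C)(C)C)C[C@@H](CCC#CCO[Si](C)(C)C(C)(C)C)[C@@]1(C)C(=O)OC | intermediate
13 | tert-butyl (3R,4S)-4-{5-[(tert-butyldimethylsilyl)oxy]pent-3-yn-1-yl}-3-formyl-3-methyl-2-methylidenepyrrolidine-1-carboxylate | C=C1N(C(=O)OC(C)(C)C)C[C@@H](CCC#CCO[Si](C)(C)C(C)(C)C)[C@@]1(C)C=O | intermediate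
14 | tert-butyl (3S,4S)-4-{5-[(tert-butyldimethylsilyl)oxy]pent-3-yn-1-yl}-3-ethynyl-3-methyl-2-methylidenepyrrolidine-1-carboxylate | C=C1N(C(=O)OC(C)(C)C)C[C@@H](CCC#CCO[Si](C)(C)C(C)(C)C)[C@@]1(C)C#C | intermediate
15 | tert-butyl (3S,4S)-3-ethynyl-4-(5-hydroxypent-3-yn-1-yl)-3-methyl-2-methylidenepyrrolidine-1-carboxylate | C=C1N(C(=O)OC(C)(C)C)C[C@@H](CCC#CCO)[C@@]1(C)C#C | intermediate
16 | N,N'-dimethoxy-N,N'-dimethyloxamide | CON(C)C(=O)C(=O)N(C)OC | starting material
17 | bromomagnesium hemiaminal from one EtMgBr and 16 | CCC(O[Mg]Br)(N(C)OC)C(=O)N(C)OC | intermediate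
18 | bis(bromomagnesium) alkoxide acetylide of 15 | C=C1N(C(=O)OC(C)(C)C)C[C@@H](CCC#CCO[Mg]Br)[C@@]1(C)C#C[Mg]Br | intermediate
19 | tert-butyl (3S,4S)-3-(3,4-dioxohex-1-yn-1-yl)-4-(5-hydroxypent-3-yn-1-yl)-3-methyl-2-methylidenepyrrolidine-1-carboxylate | C=C1N(C(=O)OC(C)(C)C)C[C@@H](CCC#CCO)[C@@]1(C)C#CC(=O)C(=O)CC | intermediate
20 | benzenesulfinate ester of 19 (epimers at sulfur) | C=C1N(C(=O)OC(C)(C)C)C[C@@H](CCC#CCOS(=O)c2ccccc2)[C@@]1(C)C#CC(=O)C(=O)CC | intermediate
21 | tert-butyl (3S,4S)-4-[3-(benzenesulfonyl)penta-3,4-dien-1-yl]-3-(3,4-dioxohex-1-yn-1-yl)-3-methyl-2-methylidenepyrrolidine-1-carboxylate | C=C1N(C(=O)OC(C)(C)C)C[C@@H](CCC(=C=C)S(=O)(=O)c2ccccc2)[C@@]1(C)C#CC(=O)C(=O)CC | intermediate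
22 | tricyclic dienone, rings C, D, E: N-Boc 2-methylidenepyrrolidine cis-fused to ring D (angular methyl and ring-fusion H cis), phenylsulfonyl on the ring D carbon of the C=C that is exocyclic to ring E, 2-oxobutanoyl on the α-carbon of the cyclopentenone | O=C1CC2=C(S(=O)(=O)c3ccccc3)CC[C@@H]3CN(C(=O)OC(C)(C)C)C(=C)[C@]3(C)C2=C1C(=O)C(=O)CC | intermediate
23 | tetracyclic N-Boc carbinolamine, rings B, C, D, E: tertiary carbinol with propionyl cis to nitrogen, both hydroxyl groups cis to the angular methyl | O=C1CC2=C(S(=O)(=O)c3ccccc3)CC[C@@H]3CN(C(=O)OC(C)(C)C)[C@]4(O)C[C@](O)(C(=O)CC)C1=C2[C@]34C | intermediate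
24 | dimethylaminomethyl derivative of 23 at the ring E methylene (epimers) | O=C1C(CN(C)C)C2=C(S(=O)(=O)c3ccccc3)CC[C@@H]3CN(C(=O)OC(C)(C)C)[C@]4(O)C[C@](O)(C(=O)CC)C1=C2[C@]34C | intermediate
25 | trimethylammonium iodide of 24 | O=C1C(C[N+](C)(C)C)C2=C(S(=O)(=O)c3ccccc3)CC[C@@H]3CN(C(=O)OC(C)(C)C)[C@]4(O)C[C@](O)(C(=O)CC)C1=C2[C@]34C.[I-] | intermediate
26 | ring E 5-methylidene ketone of 23 (cross-conjugated trienone sulfone) | O=C1C(=C)C2=C(S(=O)(=O)c3ccccc3)CC[C@@H]3CN(C(=O)OC(C)(C)C)[C@]4(O)C[C@](O)(C(=O)CC)C1=C2[C@]34C | intermediate
27 | methanol | CO | starting material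
28 | ring E 2-hydroxyethyl ketone (epimers at the ring E carbon) | O=C1C(CCO)C2=C(S(=O)(=O)c3ccccc3)CC[C@@H]3CN(C(=O)OC(C)(C)C)[C@]4(O)C[C@](O)(C(=O)CC)C1=C2[C@]34C | intermediate
29 | pentacyclic vinylogous ester, rings B to F, N-Boc carbinolamine, propionyl carbinol (epimers at the ring E carbon) | O=C1C2CCOC3=C2C2=C1[C@@](O)(C(=O)CC)C[C@@]4(O)N(C(=O)OC(C)(C)C)C[C@@H](CC3)[C@@]24C | intermediate
30 | cyclic imine (ring C as 1-pyrroline) of deprotected 29 | O=C1C2CCOC3=C2C2=C1[C@@](O)(C(=O)CC)CC4=NC[C@@H](CC3)[C@@]24C | intermediate
31 | hexacyclic ketone, keto tautomer of the deacetyl target (epimers at the ring E carbon) | O=C1C2CCOC3=C2C2=C1[C@]1(O)C[C@@]4(O)N(C[C@@H](CC3)[C@@]24C)C[C@@H](C)C1=O | intermediate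
32 | CNP0309418.1 | CC(=O)OC1=C2CCOC3=C2C2=C1[C@]1(O)C[C@@]4(O)N(C[C@@H](CC3)[C@@]24C)C[C@@H](C)C1=O | target

Total step count: 17. Longest linear sequence: 17 steps (from 1).

**Steps most likely to fail**

**Step 15 (key step).**
- What may go wrong: the cross-conjugated chromophore of 26 may compete for the light and decompose or dimerise. The exocyclic enone may oligomerise or take up methanol through oxygen. Hydrogen abstraction next to the carbamate nitrogen may also compete.
- Fallback (known chemistry; a two-carbon electrophile instead of a one-carbon radical): it sets out from 23 and comes back at 29.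
- The very acidic ring E methylene of 23 is alkylated (K2CO3, DMF, 0 °C) with 1,3,2-dioxathiolane 2,2-dioxide to the sulfate half ester F1.
- Dilute H2SO4 in wet THF hydrolyses F1 to hydroxyethyl ketone 28, and Et3N closes ring F to 29. Steps 14 and 15 then fall away.

**Step 16.**
- What may go wrong: loss of water from the β-hydroxy imine (aldol condensation) may outrun ring closure. The enol may attack the imine carbon instead of the N-methylene iminium ion. Formaldehyde may link molecules to oligomers.
- Fallback: it sets out from 29 and comes back at 31.
- With nitrogen still protected, the ethyl ketone is first converted by α-methylenation ((CH2O)n, iPr2NH·CF3CO2H, THF, reflux) into the isopropenyl ketone F2. Adducts at the tertiary ring E carbon cannot eliminate and revert.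
- CF3CO2H and then the buffer give the imine enone F3. Its nitrogen closes ring A by intramolecular conjugate addition, and water adds to the iminium carbon to give 31.

**Step 13.**
- What may go wrong: protonation and hydrolysis of the enecarbamate may outrun C–C bond formation. Closure may also stop at the carbinol epimer that cannot be bridged.
- Fallback: it sets out from 22 and comes back at 23.
- The enecarbamate is hydrolysed on purpose (oxalic acid, wet THF) to the methyl ketone F4.
- Ring B is then closed by a direct, reversible aldol addition through the magnesium enolate (MgBr2·OEt2, iPr2NEt, CH2Cl2), in which magnesium also chelates the 1,2-diketone. The keto carbamate formed closes to 23.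

**Further compounds**

F1 | step 15 | 2-(sulfooxy)ethyl derivative of 23 at the ring E methylene | O=C1C(CCOS(=O)(=O)O)C2=C(S(=O)(=O)c3ccccc3)CC[C@@H]3CN(C(=O)OC(C)(C)C)[C@]4(O)C[C@](O)(C(=O)CC)C1=C2[C@]34C
F2 | step 16 | isopropenyl ketone analogue of 29 | O=C1C2CCOC3=C2C2=C1[C@@](O)(C(=O)C(C)=C)C[C@@]4(O)N(C(=O)OC(C)(C)C)C[C@@H](CC3)[C@@]24C
F3 | step 16 | imine enone (deprotected F2, ring C as 1-pyrroline) | O=C1C2CCOC3=C2C2=C1[C@@](O)(C(=O)C(C)=C)CC4=NC[C@@H](CC3)[C@@]24C
F4 | step 13 | methyl ketone N-Boc amine from hydrolysis of 22 | O=C1CC2=C(S(=O)(=O)c3ccccc3)CC[C@H](CNC(=O)OC(C)(C)C)[C@](C)(C(C)=O)C2=C1C(=O)C(=O)CC
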